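| flask | electrophile | protic impurity | solid nucleophile | remark | time |
|---|---|---|---|---|---|
| eta | 0.40 M | 0.11 M | 0.42 M | run made earlier |  |
| zeta | 0.40 M | 0.18 M | 0.42 M | run made earlier |  |
| alpha | 0.20 M | 0.080 M | 0.42 M | run made earlier |  |
| flask | 0.40 M | 0.0800 M | 0.420 M |  | 2.0 h |

- eta (time / min: electrophile / %, target / %): 25.0: 72.4, 12.7; 50.0: 56.7, 22.7; 80.0: 49.0, 27.1; 90.0: 47.2, 27.2
- zeta (time / min: electrophile / %, target / %): 8.00: 85.3, 2.6; 20.0: 69.3, 8.7; 40.0: 52.3, 17.3; 90.0: 35.9, 25.0
- alpha (time / min: electrophile / %, target / %): 25.0: 74.0, 12.3; 50.0: 54.7, 23.9; 80.0: 42.7, 32.4; 90.0: 39.7, 32.9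

(readings scatter by 0.5 percentage points)

1. part of the electrophile that has reacted at 2.0 h
2. share of free nucleophile in free nucleophile and protonated nucleophile together, at 2.0 h

- the earlier runs were read with a standard deviation of 0.5 percentage points
- at the start none of the solid nucleophile is in solution
- the earlier runs do not show how much of nucleophile is bound; that part of a forecast is a guess

1. My unit was the molar minute, in which I measured the area under the electrophile curve, called exposure. I booked electrophile that had reacted but did not stand as target to the protic impurity, and treated the impurity's decay as pseudo-first-order in exposure: ln(charge/left) divided by exposure gives a constant.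

2. In the zeta run, that booking put the impurity left at the last reading at 0.0236 M. Trapezoids through the readings gave 20.4 M·min, so the constant read 0.0998 M⁻¹ min⁻¹.

3. The alpha run, with half the electrophile of the zeta run, gave 11.3 M·min and 0.102 M⁻¹ min⁻¹, close to the zeta value. I kept their mean, 0.101 M⁻¹ min⁻¹, as the quench constant.

4. Replacing the zeta curve by the mean of its two ends gave 24.5 M·min and a constant of 0.0831 M⁻¹ min⁻¹. That way cheats: the chord lies above the sagging curve.

5. For the flask I took the eta curve, holding its last reading up to 2.0 h: 29.0 M·min. So I expected 5.35% of the flask's impurity to stay at that time, and 18.9% of the electrophile charged to go the side way. This reckoning gives neither the part reacted nor the free share.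

6. The forecast put the part reacted at 50% (45% to 56%) and the free share at 30% (5% to 75%), adding “The free share is unmeasured”.

7. In the flask, 49.6% of the electrophile had reacted, and the free share was 16.1%.

    electrophile + nucleophile → acid set free + target (k = 0.0510 M⁻¹ min⁻¹)
    nucleophile + acid set free ⇌ protonated nucleophile, settled at all times (K = 190 M⁻¹)
    electrophile + protic impurity → quenched substrate (k = 0.100 M⁻¹ min⁻¹)
    solid nucleophile ⇌ nucleophile, rate k4*(cs4 - [nucleophile]) while solid is left; crystals form when [nucleophile] > cs4 (solubility = 0.170 M, k = 0.190 min⁻¹)
    nucleophile ⇌ dormant form (K = 11.0, k = 0.0260 min⁻¹)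

8. The flask kept 4.6% of its impurity against my 5.35%, and held 19.1% of the electrophile charged as quenched substrate against my 18.9%. For the neighbour flask, charged with 0.20 M of impurity, I took the zeta curve, its last reading held up to 2.0 h: 24.7 M·min. With the quench constant I reckoned 8.29% of that impurity left and 45.9% of the electrophile charged as quenched substrate. The neighbour flask kept 10% of its impurity and held 44.9% of the electrophile charged as quenched substrate.

(Readings and results were computed for an exercise, noise included.)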